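**Retrosynthetic overview**
1. Target 8 comes from the exocyclic 8(17)-alkene 7 by acid-mediated migration of the double bond into the tetrasubstituted C8=C9 position (last step).
2. 7 comes from the acyclic enol acetate 6 by one metal-free, ion-pair-controlled photoredox cycloisomerisation. The disconnections are C4–C5 (ring A, formed first) and C9–C10 (ring B, formed second). All stereocentres are set here, and the enol acetate carbon becomes C19H2OAc.
3. 6 comes from the (E)-enal 4 by conjugate reduction and O-acetylation.
4. 4 comes from methyl geranylgeranoate 3 by terminal allylic oxidation. 3 comes from (E,E)-farnesylacetone 1 and trimethyl phosphonoacetate 2 by Horner–Wadsworth–Emmons olefination.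

Assumption: 1 is bought as the pure 5E,9E isomer. Ring compounds carry labdane numbering (C18 = equatorial methyl on C4, C19 = axial CH2O carbon on C4, C20 = methyl on C10, C17 = carbon on C8).

Step 1
Reactants: 1 (5E,9E)-farnesylacetone; 2 trimethyl phosphonoacetate
Product: 3 methyl (2E,6E,10E)-3,7,11,15-tetramethylhexadeca-2,6,10,14-tetraenoate (methyl geranylgeranoate)
Conditions: NaH, THF, 0 °C to rt; 2Z isomer removed on silica
Reagents that add atoms: trimethyl phosphonoacetate, COC(=O)CP(=O)(OC)OC
Why: Horner–Wadsworth–Emmons olefination of a methyl ketone with a stabilised phosphonate anion gives mainly the 2E-enoate (about 4:1), the isomers are separable, and no stereocentre is formed.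

Step 2
Reactants: 3 methyl geranylgeranoate
Product: 4 methyl (2E,6E,10E,14E)-3,7,11,15-tetramethyl-16-oxohexadeca-2,6,10,14-tetraenoate
Conditions: SeO2 (1.2 equiv), 95% EtOH, reflux; recovered 3 recycled
Reagents that add atoms: selenium dioxide, O=[Se]=O
Why: Riley allylic oxidation (ene reaction, then [2,3]-sigmatropic shift) attacks the least hindered, electron-rich terminal alkene at its E-methyl group and runs on to the (E)-enal, while the enoate alkene is deactivated and no stereocentre is formed.

Step 3
Reactants: 4 terminal (E)-enal
Product: 6 methyl (2E,6E,10E,15E)-16-acetoxy-3,7,11,15-tetramethylhexadeca-2,6,10,15-tetraenoate, via saturated aldehyde 5 (not isolated)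
Conditions: Hantzsch ester (1.1 equiv), Bn2NH·CF3CO2H (10 mol %), THF, rt; THF stripped, then Ac2O, KOAc, 120 °C, same flask
Reagents that add atoms: acetic anhydride, CC(=O)OC(C)=O
Why: Iminium-catalysed transfer hydrogenation with the Hantzsch ester reduces only the enal C=C, and acetate-mediated enolisation with O-acetylation (enol ester formation) then flattens the transient C15 centre of 5, so 6 carries no stereocentre (about 2:1 E/Z at C15=C16, both isomers used because C16 ends as a CH2 group).

Step 4
Reactants: 6 acyclic enol acetate
Product: 7 methyl (13E)-19-acetoxylabda-8(17),13-dien-15-oate, (4S,5R,9S,10R): trans-decalin, 5α-H, 9α-H, 10β-CH3, 4β (axial) CH2OAc, 4α CH3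
Conditions: ion-pair photocatalyst (3 mol %: 9-mesityl-3,6-di-tert-butyl-10-phenylacridinium cation, confined BINOL-derived N-triflyl imidodiphosphorimidate (IDPi) anion, antipode chosen for the 10β-methyl series), 2,4,6-triisopropylbenzenethiol (20 mol %), CH2Cl2–pentane, −78 °C, 450 nm LED, Ar
Reagents that add atoms: none
Why: Proposed new method: blue-light excitation of the acridinium cation removes one electron from the enol acetate, the π bond of 6 that is easiest to oxidise (about 0.3 V below the trialkyl alkenes, the enoate is inert), and the radical cation, held as a tight ion pair in the confined chiral IDPi anion in a non-polar medium, is attacked at C4 by the C5=C10 alkene through a chair–chair fold, so that charge passes to the tertiary centres C10 and then C8 (an α-acetoxy cation is the poorer alternative) while spin stays on C19; the anion pocket selects one face of planar C4 and fixes the absolute sense, the two E-alkenes give anti additions and hence the trans ring fusion (5α-H, 10β-CH3) and 9α-H, and the flat C19 carbon rather than the C18 methyl takes the pseudo-axial site next to the C20 methyl, which gives 4S; the bulky anion then removes the most exposed proton (C17-H) to leave the exocyclic alkene, the thiol gives H to the C19 radical to make CH2OAc, and the thiyl radical re-oxidises the acridinyl radical and takes up the proton, so the event is a redox-neutral isomerisation without by-product; the closest known reaction types are acridinium/thiol anti-Markovnikov alkene hydrofunctionalisation, anodic enol ether–olefin coupling, counteranion-directed photoredox catalysis of olefin radical cations and IDPi-catalysed polyene cyclisation.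

Step 5
Reactants: 7 exocyclic alkene (minor endocyclic alkene isomers carried along)
Product: 8 methyl (13E)-19-acetoxylabda-8,13-dien-15-oate, (4S,5R,10S), the target
Conditions: TsOH·H2O (20 mol %), toluene, 80 °C, to equilibrium; residual isomers removed on AgNO3–silica
Reagents that add atoms: none
Why: Brønsted-acid alkene isomerisation through the tertiary C8 cation drains the alkene isomers into the tetrasubstituted C8=C9 alkene, the thermodynamic sink known for labd-8(17)-enes, while the deactivated enoate does not attack under these mild conditions, the C9 centre is erased, and C4, C5 and C10 are untouched.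

**Compound list**
1 | (5E,9E)-6,10,14-trimethylpentadeca-5,9,13-trien-2-one ((E,E)-farnesylacetone) | CC(=O)CC/C=C(\C)CC/C=C(\C)CCC=C(C)C | starting material
2 | trimethyl phosphonoacetate | COC(=O)CP(=O)(OC)OC | starting material
3 | methyl (2E,6E,10E)-3,7,11,15-tetramethylhexadeca-2,6,10,14-tetraenoate | COC(=O)/C=C(\C)CC/C=C(\C)CC/C=C(\C)CCC=C(C)C | intermediate
4 | methyl (2E,6E,10E,14E)-3,7,11,15-tetramethyl-16-oxohexadeca-2,6,10,14-tetraenoate | COC(=O)/C=C(\C)CC/C=C(\C)CC/C=C(\C)CC/C=C(\C)C=O | intermediate
5 | methyl (2E,6E,10E)-3,7,11,15-tetramethyl-16-oxohexadeca-2,6,10-trienoate (racemic at C15, not isolated) | COC(=O)/C=C(\C)CC/C=C(\C)CC/C=C(\C)CCCC(C)C=O | intermediate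
6 | methyl (2E,6E,10E,15E)-16-acetoxy-3,7,11,15-tetramethylhexadeca-2,6,10,15-tetraenoate (major isomer) | COC(=O)/C=C(\C)CC/C=C(\C)CC/C=C(\C)CCC/C(C)=C/OC(C)=O | intermediate
7 | methyl (13E)-19-acetoxylabda-8(17),13-dien-15-oate, (4S,5R,9S,10R) | COC(=O)/C=C(\C)CC[C@H]1C(=C)CC[C@H]2[C@@](C)(COC(C)=O)CCC[C@]12C | intermediate
8 | methyl (13E)-19-acetoxylabda-8,13-dien-15-oate, (4S,5R,10S) | COC(=O)/C=C(\C)CCC1=C(C)CC[C@H]2[C@@](C)(COC(C)=O)CCC[C@]12C | target

**Total step count:** 5. **Longest linear sequence:** 5.

**Three steps most likely to fail**

Step 4 (the new cycloisomerisation). The risks are a loose ion pair and low ee, the C4 epimer, collapse of the first intermediate to a cyclobutane, and thiol trapping of the cations. The fallback uses known chemistry, sets out from 3 and comes back at 7.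
- Terminal-selective bromohydrin formation (NBS, THF–H2O, 0 °C) gives the racemic terminal bromohydrin F1.
- K2CO3 in MeOH closes it to the terminal epoxide F2.
- H5IO6 cleaves the epoxide to the trisnor aldehyde F3.
- Wittig reaction with (triphenylphosphoranylidene)acetaldehyde gives the unbranched (E)-enal F4.
- Hantzsch ester with dibenzylammonium trifluoroacetate gives the unbranched saturated aldehyde F5.
- Organo-SOMO polyene cyclisation gives the 18-nor bicyclic aldehyde F6. The established conditions are chiral 2-tert-butyl-3-methyl-5-(1-naphthylmethyl)imidazolidin-4-one trifluoroacetate (30 mol %, the antipode for the 10β-methyl series), Cu(OTf)2 (2.5 equiv), NaO2CCF3, CF3CO2H, i-PrCN–DME, rt. The cascade ends by oxidation of the C8 radical by divalent copper and proton loss.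
- KOt-Bu and MeI in THF at −20 °C methylate the exocyclic aldehyde enolate from the open α face, opposite the C10 methyl. The formyl group therefore ends axial in the quaternary aldehyde F7.
- NaBH4 in MeOH gives the primary alcohol F8, and Ac2O–pyridine returns to 7.

Step 2 (Riley oxidation). The risks are attack at inner allylic positions, over-oxidation and a yield near 30–40%. The fallback sets out from 3 and comes back at 4. Cross-metathesis of the terminal isopropylidene unit with methacrolein (second-generation Hoveyda–Grubbs catalyst, CH2Cl2, 40 °C) exchanges the alkene terminus for the (E)-2-methylenal directly instead of oxidising a C–H bond. This detour makes no new compound (entry F0).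

Step 5 (alkene migration). The risks are an incomplete equilibrium with the 7-ene and acid-driven closure of a third ring onto the enoate. The fallback sets out from 7 and comes back at 8. Markovnikov addition of HCl (AcCl–EtOH in CH2Cl2, −20 °C) traps the C8 cation as the tertiary 8-chloride F9 before it can reach the enoate. Li2CO3–LiBr in DMF at 100 °C then eliminates HCl in the Zaitsev sense under non-acidic conditions.

**Further compounds**
F1 | step 4 | methyl (2E,6E,10E)-14-bromo-15-hydroxy-3,7,11,15-tetramethylhexadeca-2,6,10-trienoate (racemic) | COC(=O)/C=C(\C)CC/C=C(\C)CC/C=C(\C)CCC(Br)C(C)(C)O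
F2 | step 4 | methyl (2E,6E,10E)-14,15-epoxy-3,7,11,15-tetramethylhexadeca-2,6,10-trienoate (racemic) | COC(=O)/C=C(\C)CC/C=C(\C)CC/C=C(\C)CCC1OC1(C)C
F3 | step 4 | methyl (2E,6E,10E)-3,7,11-trimethyl-14-oxotetradeca-2,6,10-trienoate | COC(=O)/C=C(\C)CC/C=C(\C)CC/C=C(\C)CCC=O
F4 | step 4 | methyl (2E,6E,10E,14E)-3,7,11-trimethyl-16-oxohexadeca-2,6,10,14-tetraenoate | COC(=O)/C=C(\C)CC/C=C(\C)CC/C=C(\C)CC/C=C/C=O
F5 | step 4 | methyl (2E,6E,10E)-3,7,11-trimethyl-16-oxohexadeca-2,6,10-trienoate | COC(=O)/C=C(\C)CC/C=C(\C)CC/C=C(\C)CCCCC=O
F6 | step 4 | methyl (13E)-19-oxo-18-norlabda-8(17),13-dien-15-oate (4α equatorial CHO, 5α-H, 9α-H, 10β-CH3) | COC(=O)/C=C(\C)CC[C@H]1C(=C)CC[C@H]2[C@H](C=O)CCC[C@]12C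
F7 | step 4 | methyl (13E)-19-oxolabda-8(17),13-dien-15-oate (4β axial CHO, 4α CH3) | COC(=O)/C=C(\C)CC[C@H]1C(=C)CC[C@H]2[C@@](C)(C=O)CCC[C@]12C
F8 | step 4 | methyl (13E)-19-hydroxylabda-8(17),13-dien-15-oate | COC(=O)/C=C(\C)CC[C@H]1C(=C)CC[C@H]2[C@@](C)(CO)CCC[C@]12C
F0 | step 2 | none | none
F9 | step 5 | methyl (13E)-19-acetoxy-8α-chlorolabd-13-en-15-oate | COC(=O)/C=C(\C)CC[C@H]1[C@](C)(Cl)CC[C@H]2[C@@](C)(COC(C)=O)CCC[C@]12C
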